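## Retrosynthetic overview

- No ring is formed: rings A, C and B are bought intact as apigenin; the work is three O- or C-functionalisations and one deprotection.
- Key disconnection: the C6–OCH3 bond (C–O), made by direct C6–H methoxylation of ring A with methanol.
- 4'-O–SO3 bond: sulfation of the only reactive phenol left after O7 is blocked.
- 7-O–benzyl bond: put on first at the most acidic phenol, removed last by hydrogenolysis, which aryl sulfates survive.

Assumption: the target has no stereocentre (it is achiral), so there is no enantiomer to control; the sulfate is carried as its potassium salt and set free as the hydrogen sulfate drawn only in the last step.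

## Route

Step 1
Reactants: 1 apigenin; 2 benzyl bromide
Product: 3 7-O-benzylapigenin
Conditions: BnBr (1.05 equiv), K2CO3 (1.1 equiv), DMF, 25 °C, 16 h
Reagents that add atoms: benzyl bromide, BrCc1ccccc1
Why: Williamson ether synthesis with one equivalent of weak base alkylates the most acidic phenol, 7-OH (para to the C4 carbonyl), ahead of 4'-OH and the hydrogen-bonded 5-OH; no stereocentre is formed.

Step 2
Reactants: 3 7-O-benzylapigenin; 4 sulfur trioxide–pyridine complex; 5 potassium hydroxide
Product: 7 potassium 7-O-benzylapigenin 4'-sulfate, via pyridinium 7-O-benzylapigenin 4'-sulfate 6 (not isolated)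
Conditions: SO3·pyridine (3 equiv), pyridine, 25 °C, 12 h; then KOH/MeOH to pH 8, 0 °C; C18 chromatography
Reagents that add atoms: sulfur trioxide–pyridine complex, O=S(=O)([O-])[n+]1ccccc1; potassium hydroxide, [K+].[OH-]
Why: O-sulfation of a phenol by an SO3–amine complex reaches only 4'-OH, since O7 is benzylated and 5-OH is locked in its hydrogen bond to the C4 carbonyl, and KOH then exchanges pyridinium for potassium (salt metathesis).

Step 3
Reactants: 7 potassium 7-O-benzylapigenin 4'-sulfate; 8 methanol
Product: 10 potassium 7-O-benzylhispidulin 4'-sulfate, via potassium 7-O-benzyl-6-iodoapigenin 4'-sulfate 9 (not isolated)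
Conditions: CuI (20 mol%), KI (30 mol%), 3,4,7,8-tetramethyl-1,10-phenanthroline (40 mol%), K3PO4 (3 equiv), MeOH, 90 °C, sealed vessel, air dosed in portions (about 0.6 equiv O2 in total), 16 h; then KH2PO4 (aq) to pH 6–7, C18 chromatography
Reagents that add atoms: methanol, CO
Why: Proposed new method: an iodide-relay, copper-catalysed aerobic C6–H methoxylation in which divalent copper (from CuI and O2) oxidises iodide to electrophilic iodine, the 5-phenoxide is iodinated at C6 (the only free position ortho to O5 and the site electrophilic iodine takes in 5-hydroxy-7-alkoxyflavones), and monovalent copper/phenanthroline then couples the aryl iodide 9 with methoxide in an Ullmann-type C–O coupling that returns the iodide, so that the net equation is 7 + MeOH + ½ O2 → 10 + H2O with water as the only co-product and any proto-deiodination simply feeds 7 back into the cycle; the closest known reaction types are the copper-catalysed aerobic halogenation of electron-rich arenes and the copper-catalysed methoxylation of aryl iodides and 6-bromoflavones, which have not been merged into one catalytic cycle.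

Step 4
Reactants: 10 potassium 7-O-benzylhispidulin 4'-sulfate
Product: 12 hispidulin 4'-sulfate, via potassium hispidulin 4'-sulfate 11 (not isolated)
Conditions: H2 (1 atm), 10% Pd/C, MeOH–H2O 4:1, 25 °C, 3 h; filter; then HCl (1.00 equiv, 0.1 M aq), 0 °C, freeze-dry, take up in cold dry acetone, filter off KCl
Reagents that add atoms: none
Why: Catalytic hydrogenolysis of a benzyl aryl ether over Pd/C at 1 atm spares the aryl sulfate monoester, the methyl ether and the flavone C2=C3 bond, and one equivalent of HCl then protonates the sulfate salt to the hydrogen sulfate drawn.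

## Compound list

No compound in the route has a stereocentre.

1 | apigenin, 5,7-dihydroxy-2-(4-hydroxyphenyl)-4H-chromen-4-one | O=c1cc(-c2ccc(O)cc2)oc2cc(O)cc(O)c12 | starting material
2 | benzyl bromide | BrCc1ccccc1 | starting material
3 | 7-O-benzylapigenin, 7-(benzyloxy)-5-hydroxy-2-(4-hydroxyphenyl)-4H-chromen-4-one | O=c1cc(-c2ccc(O)cc2)oc2cc(OCc3ccccc3)cc(O)c12 | intermediate
4 | sulfur trioxide–pyridine complex | O=S(=O)([O-])[n+]1ccccc1 | starting material
5 | potassium hydroxide | [K+].[OH-] | starting material
6 | pyridinium 4-[7-(benzyloxy)-5-hydroxy-4-oxo-4H-chromen-2-yl]phenyl sulfate | O=c1cc(-c2ccc(OS(=O)(=O)[O-])cc2)oc2cc(OCc3ccccc3)cc(O)c12.c1cc[nH+]cc1 | intermediate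
7 | potassium 4-[7-(benzyloxy)-5-hydroxy-4-oxo-4H-chromen-2-yl]phenyl sulfate | O=c1cc(-c2ccc(OS(=O)(=O)[O-])cc2)oc2cc(OCc3ccccc3)cc(O)c12.[K+] | intermediate
8 | methanol | CO | starting material
9 | potassium 4-[7-(benzyloxy)-5-hydroxy-6-iodo-4-oxo-4H-chromen-2-yl]phenyl sulfate | O=c1cc(-c2ccc(OS(=O)(=O)[O-])cc2)oc2cc(OCc3ccccc3)c(I)c(O)c12.[K+] | intermediate
10 | potassium 4-[7-(benzyloxy)-5-hydroxy-6-methoxy-4-oxo-4H-chromen-2-yl]phenyl sulfate | COc1c(OCc2ccccc2)cc2oc(-c3ccc(OS(=O)(=O)[O-])cc3)cc(=O)c2c1O.[K+] | intermediate
11 | potassium 4-(5,7-dihydroxy-6-methoxy-4-oxo-4H-chromen-2-yl)phenyl sulfate | COc1c(O)cc2oc(-c3ccc(OS(=O)(=O)[O-])cc3)cc(=O)c2c1O.[K+] | intermediate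
12 | hispidulin 4'-sulfate, 4-(5,7-dihydroxy-6-methoxy-4-oxo-4H-chromen-2-yl)phenyl hydrogen sulfate | COc1c(O)cc2oc(-c3ccc(OS(=O)(=O)O)cc3)cc(=O)c2c1O | target

## Step count and risks

Total steps: 4. Longest linear sequence: 4 steps (1 → 3 → 7 → 10 → 12).

**Step 3 (proposed new step, highest risk).** The relay may stall because O2 and the Ullmann step compete for monovalent copper. Iodination may also go partly to C8, or the product may be iodinated again at C8; the 6-OMe position must be confirmed by HMBC and NOE. Fallback with known chemistry, setting out from 7 and coming back at 10: iodinate 7 with benzyltrimethylammonium dichloroiodate (BnMe3N·ICl2, 1.1 equiv) and CaCO3 in CH2Cl2–MeOH at 25 °C, the established C6-selective iodination of 5-hydroxy-7-alkoxyflavones. Isolate the iodide 9. Then run a separate, oxygen-free Ullmann-type methoxylation (CuI 10 mol%, 3,4,7,8-tetramethyl-1,10-phenanthroline 20 mol%, K3PO4, MeOH, 90 °C, argon) to 10. This detour makes no compound outside the list (F0).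

**Step 1.** The 7-OH over 4'-OH selectivity rests on roughly one pKa unit, so the 7,4'-dibenzyl ether and some 4'-ether can erode the yield. Fallback, setting out from 1 and coming back at 3: peracetylate apigenin (Ac2O, pyridine) to apigenin 5,7,4'-triacetate F1. Treat F1 with BnBr, K2CO3 and KI in refluxing acetone; the most labile 7-acetate is lost and the freed phenoxide is benzylated in the same pot, giving 7-O-benzylapigenin 5,4'-diacetate F2. Remove the two remaining acetates with K2CO3 in MeOH at 25 °C to reach 3.

**Step 4.** Prolonged hydrogenation can start to reduce the C2=C3 bond, and traces of copper or iodide from step 3 can poison Pd/C. The free hydrogen sulfate is also acid-labile and must be kept cold and isolated quickly. Fallback, setting out from 10 and coming back at 12 by way of 11: cleave the 7-O-benzyl group without hydrogen by thiolate SN2 dealkylation (PhSH 1.5 equiv, K2CO3, NMP, 80 °C). The 7-oxygen is a vinylogous carboxylate and so a good leaving group, while the 6-methyl ether and the sulfate monoanion do not react at this temperature. Wash out benzyl phenyl sulfide, then protonate 11 with 1.00 equiv HCl at 0 °C as in the main route. This detour makes no compound outside the list (F0).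

## Further compounds

F1 | step 1 | apigenin 5,7,4'-triacetate | CC(=O)Oc1ccc(-c2cc(=O)c3c(OC(C)=O)cc(OC(C)=O)cc3o2)cc1
F2 | step 1 | 7-O-benzylapigenin 5,4'-diacetate | CC(=O)Oc1ccc(-c2cc(=O)c3c(OC(C)=O)cc(OCc4ccccc4)cc3o2)cc1
F0 | step 3 | none | none
F0 | step 4 | none | none
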